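Look at the delta run first: with 5.1 mM of free catalyst against 3 mM of impurity it is still losing starting material at 48.0 h, with 44.5 % left, while alpha, theta and gamma, with 2.5 mM of catalyst, stop near 92.2 %.

| setting | alpha | theta | gamma | delta | spring | autumn | dusk | dawn |
|---|---|---|---|---|---|---|---|---|
| starting material | 0.16 M | 0.34 M | 0.76 M | 0.25 M | 0.12 M | 0.25 M | 0.25 M | 1.0 M |
| partner | 0.225 M | 0.225 M | 0.225 M | 0.225 M | 0.225 M | 0.225 M | 0.225 M | 0.225 M |
| free catalyst | 2.5 mM | 2.5 mM | 2.5 mM | 5.1 mM | 5.0 mM | 2.5 mM | 10 mM | 4.0 mM |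
| impurity | 3 mM | 3 mM | 3 mM | 3 mM | 0.80 mM | 3.0 mM | 3.0 mM | 3.0 mM |
| remark | run made earlier | run made earlier | run made earlier | run made earlier |  |  |  |  |
| time |  |  |  |  | 3.0 d | 3.0 d | 3.0 d | 3.0 d |

| run | time / h | target / % | starting material / % |
|---|---|---|---|
| alpha | 5.00 | 5.0 | 93.4 |
| alpha | 12.0 | 3.7 | 92.8 |
| alpha | 25.0 | 3.2 | 91.2 |
| alpha | 40.0 | 0 | 92.3 |
| alpha | 48.0 | 2.9 | 93.4 |
| theta | 5.00 | 4.1 | 95.9 |
| theta | 12.0 | 2.9 | 93.8 |
| theta | 25.0 | 2.0 | 92.6 |
| theta | 40.0 | 1.9 | 92.2 |
| theta | 48.0 | 0.3 | 90.5 |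
| gamma | 10.0 | 4.7 | 94.5 |
| gamma | 20.0 | 1.6 | 96.1 |
| gamma | 30.0 | 3.1 | 93.9 |
| gamma | 40.0 | 1.7 | 93.0 |
| gamma | 48.0 | 1.2 | 92.0 |
| delta | 5.00 | 9.9 | 86.3 |
| delta | 12.0 | 12.7 | 76.7 |
| delta | 25.0 | 15.0 | 62.7 |
| delta | 40.0 | 13.8 | 49.3 |
| delta | 48.0 | 14.5 | 44.5 |

(standard deviation of a reading: 1 percentage point)

- no earlier run changes the charge of impurity; that part of a forecast is a guess

* ranking by amount of target, in percent of the starting material charged, from high to low, at 3.0 d (spring / autumn / dusk / dawn)
* the amount of target, in percent of the starting material charged of the flask you put first, at 3.0 d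
* the amount of target, in percent of the starting material charged of the flask you put last, at 3.0 d

So you take the impurity whole off the catalyst charge, for in alpha it stands above the catalyst. I assume each impurity removes one catalyst, and I divide the surviving catalyst by the starting material charged. This margin, q, is 3.50 % for spring. Dusk has 2.80 %, delta 0.840 %, dawn 0.100 % and autumn −0.200 %. Ranking by q, I put spring above dusk, dusk above dawn, and dawn above autumn.

Now the bracket. Let s be target over starting material consumed. It reads 0.261 at delta's last reading, down from 0.402 at 25.0 h, so I use it as a ceiling. Spring has partner in excess, so its ceiling is s at full conversion, 26.1 %. Its floor is delta's 14.5 %, because spring has the larger margin. I commit to the middle, 20.3 %. In dawn, partner is the limiting reagent: at one partner per starting material, the ceiling is 5.88 %. Autumn should stop like alpha, which gives me about 1.72 %.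

The forecast says dawn > spring > dusk > autumn, with 10 % first and 0.6 % last, reasoning for dawn that “about half of the starting material remains”. Its top stands above my dawn ceiling and below my spring floor, so here we differ.

The simulation gives spring > dusk > dawn > autumn: spring 19.2 %, dusk 16.8 %, dawn 3.64 %, autumn 1.41 %.

    starting material + free catalyst ⇌ catalyst intermediate A (K = 7.50 M⁻¹, k = 0.0270 M⁻¹ s⁻¹)
    partner + catalyst intermediate A ⇌ catalyst intermediate B (K = 3.40 M⁻¹, k = 0.00820 M⁻¹ s⁻¹)
    catalyst intermediate B ⇌ released group + catalyst intermediate C (K = 0.130 M, k = 0.00730 s⁻¹)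
    catalyst intermediate C → free catalyst + target (k = 0.00850 s⁻¹)
    target ⇌ isomer of the product (K = 4.50, k = 2.60 × 10⁻⁵ s⁻¹)
    free catalyst + impurity → spent catalyst (k = 0.160 M⁻¹ s⁻¹)

The flasks stand in the order of q, with spring's 3.50 % first. The relaxation half-life of target and isomer of the product, 0.252 d in autumn, is short against the 3.0 d allowed, and spring holds 19.2 % of target beside 78.8 % of isomer. Now take the neighbour of autumn charged with 0.0018 M of impurity. Its q is 0.280 %, above dawn's and below delta's, so you expect target between 3.64 % and 14.5 %. That flask gives 9.20 %.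

Readings and results are simulated with made-up constants; scatter was added.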